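The plan opens the pyran ring of the 2,2-dimethyl-2H-chromene (O1, C2, C3, C4, C4a, C8a) across C3=C4 and O1–C2. C4a lies between two oxygenated carbons (C5 and C8a). The precursor is therefore a biaryl 2,6-dihydroxybenzaldehyde whose two hydroxyls are equivalent, and no regiochemical question arises. One operation converts this unprotected tetraphenol aldehyde into the target: amine-catalysed Petasis borono-Mannich alkenylation with 2-methylprop-1-enylboronic acid, amine expulsion to a vinyl ortho-quinone methide, and oxa-6π electrocyclisation. The aldehyde comes from a Negishi union of a 2,6-diprenylated arylzinc (ring A) with a 4-chloro-2,6-dialkoxybenzaldehyde (ring B).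

Key step: step 8

Remark on the chemistry: the target has no stereocentre, and its biaryl axis (two ortho prenyl groups on ring A, two ortho hydrogens on ring B) should rotate freely. The compound is therefore achiral on the laboratory time scale and no enantiocontrol is needed.
Labels: ring A is the catechol ring, ring B is the arene of the chromene, and prenyl is 3-methylbut-2-en-1-yl.

Step 1
Reactants: 1 4,5-dibromobenzene-1,2-diol
Product: 2 1,2-dibromo-4,5-bis(methoxymethoxy)benzene
Conditions: NaH (2.4 equiv), MOMCl (2.4 equiv), DMF, 0 °C to rt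
Reagents that add atoms: chloromethyl methyl ether (MOMCl), COCCl
Why: Williamson-type O-alkylation of the catecholate gives MOM acetals that survive all later organometallic steps and later act as ortho-directing groups.

Step 2
Reactants: 2 1,2-dibromo-4,5-bis(methoxymethoxy)benzene; 3 1-bromo-3-methylbut-2-ene (prenyl bromide)
Product: 5 1-bromo-4,5-bis(methoxymethoxy)-2-(3-methylbut-2-en-1-yl)benzene, via [2-bromo-4,5-bis(methoxymethoxy)phenyl]magnesium chloride 4 (not isolated)
Conditions: i-PrMgCl·LiCl (1.05 equiv), THF, −15 °C; then CuI (10 mol %), 3 (1.3 equiv), −15 °C to rt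
Reagents that add atoms: none
Why: Bromine–magnesium exchange should stop after one of the two homotopic C–Br bonds, because the ortho bromine speeds the first exchange and the arylmagnesium resists a second, and copper-catalysed allylic substitution on the γ,γ-disubstituted bromide then takes place at the primary carbon (SN2).

Step 3
Reactants: 5 1-bromo-4,5-bis(methoxymethoxy)-2-(3-methylbut-2-en-1-yl)benzene; 3 1-bromo-3-methylbut-2-ene
Product: 7 2-bromo-4,5-bis(methoxymethoxy)-1,3-bis(3-methylbut-2-en-1-yl)benzene, via [2-bromo-5,6-bis(methoxymethoxy)-3-(3-methylbut-2-en-1-yl)phenyl]lithium 6 (not isolated)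
Conditions: LDA (1.15 equiv), THF, −78 °C; then CuBr·SMe2 (10 mol %), 3 (1.5 equiv), −78 to −20 °C
Reagents that add atoms: none
Why: Directed ortho-metalation removes the only aromatic proton flanked by both Br and OMOM, the ortho-bromoaryllithium is held at −78 °C to suppress LiBr loss, and copper-catalysed SN2 allylation installs the second prenyl group.

Step 4
Reactants: 8 5-chlorobenzene-1,3-diol
Product: 9 1-chloro-3,5-bis(methoxymethoxy)benzene
Conditions: NaH (2.4 equiv), MOMCl (2.4 equiv), DMF, 0 °C to rt
Reagents that add atoms: chloromethyl methyl ether (MOMCl), COCCl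
Why: Williamson-type O-alkylation protects both phenols and sets up cooperative direction of the next lithiation.

Step 5
Reactants: 9 1-chloro-3,5-bis(methoxymethoxy)benzene
Product: 11 4-chloro-2,6-bis(methoxymethoxy)benzaldehyde, via [4-chloro-2,6-bis(methoxymethoxy)phenyl]lithium 10 (not isolated)
Conditions: n-BuLi (1.1 equiv), THF, −20 to 0 °C; DMF (2 equiv), 0 °C to rt; H2O
Reagents that add atoms: N,N-dimethylformamide, CN(C)C=O
Why: Directed ortho-metalation occurs at the C–H between the two chelating OMOM groups while the C–Cl bond is inert to n-BuLi, and formylation with DMF places the formyl carbon (the future C4) between the two oxygens.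

Step 6
Reactants: 7 2-bromo-4,5-bis(methoxymethoxy)-1,3-bis(3-methylbut-2-en-1-yl)benzene; 11 4-chloro-2,6-bis(methoxymethoxy)benzaldehyde
Product: 14 3,3',4',5-tetrakis(methoxymethoxy)-2',6'-bis(3-methylbut-2-en-1-yl)-[1,1'-biphenyl]-4-carbaldehyde, via [3,4-bis(methoxymethoxy)-2,6-bis(3-methylbut-2-en-1-yl)phenyl]lithium 12 (not isolated), via [3,4-bis(methoxymethoxy)-2,6-bis(3-methylbut-2-en-1-yl)phenyl]zinc chloride 13 (not isolated)
Conditions: 7 (1.2 equiv), n-BuLi, THF, −78 °C, 15 min; ZnCl2 (1.3 equiv), −78 °C to rt; then 11, Pd2(dba)3 (1 mol %), RuPhos (4 mol %), THF, 65 °C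
Reagents that add atoms: none
Why: In this Negishi coupling, fast Br–Li exchange and immediate transmetalation give a di-ortho-substituted arylzinc that leaves the aldehyde alone, and a bulky biarylphosphine–palladium catalyst is the established answer for hindered arylzincs with an aryl chloride activated by a para formyl group.

Step 7
Reactants: 14 3,3',4',5-tetrakis(methoxymethoxy)-2',6'-bis(3-methylbut-2-en-1-yl)-[1,1'-biphenyl]-4-carbaldehyde
Product: 15 3,3',4',5-tetrahydroxy-2',6'-bis(3-methylbut-2-en-1-yl)-[1,1'-biphenyl]-4-carbaldehyde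
Conditions: HCl (about 1 M) in MeOH–THF, 40 °C, Ar
Reagents that add atoms: none
Why: Acid-catalysed acetal solvolysis transfers the four MOM groups to methanol, and at this acidity and temperature it should be faster than cyclisation of the prenyl group onto the neighbouring phenol.

Step 8
Reactants: 15 3,3',4',5-tetrahydroxy-2',6'-bis(3-methylbut-2-en-1-yl)-[1,1'-biphenyl]-4-carbaldehyde; 16 (2-methylprop-1-en-1-yl)boronic acid
Product: 19 clusiachromene D, via Petasis adduct 4-[1-(dibenzylamino)-3-methylbut-2-en-1-yl]-2',6'-bis(3-methylbut-2-en-1-yl)-[1,1'-biphenyl]-3,3',4',5-tetrol 17 (not isolated), via vinyl ortho-quinone methide 3-[3,4-dihydroxy-2,6-bis(3-methylbut-2-en-1-yl)phenyl]-5-hydroxy-6-(3-methylbut-2-en-1-ylidene)cyclohexa-2,4-dien-1-one 18 (not isolated)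
Conditions: 16 (3 equiv), Bn2NH (30 mol %), degassed 1,4-dioxane, 90 °C, Ar; aqueous work-up
Reagents that add atoms: none
Why: Dibenzylamine condenses with the aldehyde of 15 to an iminium ion, an ortho phenol binds 16 as a boronate ate complex and passes its alkenyl carbon intramolecularly to the iminium carbon (C4–C3 bond, Petasis borono-Mannich reaction) to give 17, and at 90 °C the phenol expels the amine so that the vinyl ortho-quinone methide 18 closes O1–C2 by oxa-6π electrocyclisation, which leaves C3=C4 as the double bond, rearomatises ring B and returns the amine for the next turnover. The closest known reaction type is the amine-catalysed Petasis synthesis of 2H-chromenes from salicylaldehydes and alkenylboronic acids, and 18 is the kind of intermediate through which phenol–prenal chromenylations run. The only ring closed is the six-membered pyran, formed by a thermally allowed disrotatory 6π electrocyclisation of the O1=C8a–C4a=C4–C3=C2 array. No stereocentre is created, since C2 carries two methyl groups and the racemic amine-bearing carbon of 17 becomes sp2. The step needs site selectivity between the two ring-B phenols, and the substrate removes the question because both hydroxyls flank the formyl group and are symmetry-equivalent, so either one, and after proton shift either alkene geometry of 18, leads to 19, while the position of the formyl carbon fixes C4a between C5–OH and C8a–O. The prenyl alkenes are inert, only the ortho-hydroxy aldehyde can activate boron for transfer, and the excess of 16 covers its reversible esterification by the ring-A catechol, which aqueous work-up releases.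

Compound list
1 | 4,5-dibromobenzene-1,2-diol | Oc1cc(Br)c(Br)cc1O | starting material
2 | 1,2-dibromo-4,5-bis(methoxymethoxy)benzene | COCOc1cc(Br)c(Br)cc1OCOC | intermediate
3 | 1-bromo-3-methylbut-2-ene (prenyl bromide) | CC(C)=CCBr | starting material
4 | [2-bromo-4,5-bis(methoxymethoxy)phenyl]magnesium chloride (formed in situ) | COCOc1cc(Br)c([Mg]Cl)cc1OCOC | intermediate
5 | 1-bromo-4,5-bis(methoxymethoxy)-2-(3-methylbut-2-en-1-yl)benzene | COCOc1cc(Br)c(CC=C(C)C)cc1OCOC | intermediate
6 | [2-bromo-5,6-bis(methoxymethoxy)-3-(3-methylbut-2-en-1-yl)phenyl]lithium (formed in situ) | COCOc1c([Li])c(Br)c(CC=C(C)C)cc1OCOC | intermediate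
7 | 2-bromo-4,5-bis(methoxymethoxy)-1,3-bis(3-methylbut-2-en-1-yl)benzene | COCOc1c(CC=C(C)C)c(Br)c(CC=C(C)C)cc1OCOC | intermediate
8 | 5-chlorobenzene-1,3-diol | Oc1cc(O)cc(Cl)c1 | starting material
9 | 1-chloro-3,5-bis(methoxymethoxy)benzene | COCOc1cc(Cl)cc(OCOC)c1 | intermediate
10 | [4-chloro-2,6-bis(methoxymethoxy)phenyl]lithium (formed in situ) | COCOc1cc(Cl)cc(OCOC)c1[Li] | intermediate
11 | 4-chloro-2,6-bis(methoxymethoxy)benzaldehyde | COCOc1cc(Cl)cc(OCOC)c1C=O | intermediate
12 | [3,4-bis(methoxymethoxy)-2,6-bis(3-methylbut-2-en-1-yl)phenyl]lithium (formed in situ) | COCOc1c(CC=C(C)C)c([Li])c(CC=C(C)C)cc1OCOC | intermediate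
13 | [3,4-bis(methoxymethoxy)-2,6-bis(3-methylbut-2-en-1-yl)phenyl]zinc chloride (formed in situ) | COCOc1c(CC=C(C)C)c([Zn]Cl)c(CC=C(C)C)cc1OCOC | intermediate
14 | 3,3',4',5-tetrakis(methoxymethoxy)-2',6'-bis(3-methylbut-2-en-1-yl)-[1,1'-biphenyl]-4-carbaldehyde | COCOc1c(CC=C(C)C)c(-c2cc(OCOC)c(C=O)c(OCOC)c2)c(CC=C(C)C)cc1OCOC | intermediate
15 | 3,3',4',5-tetrahydroxy-2',6'-bis(3-methylbut-2-en-1-yl)-[1,1'-biphenyl]-4-carbaldehyde | CC(C)=CCc1cc(O)c(O)c(CC=C(C)C)c1-c1cc(O)c(C=O)c(O)c1 | intermediate
16 | (2-methylprop-1-en-1-yl)boronic acid | CC(C)=CB(O)O | starting material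
17 | 4-[1-(dibenzylamino)-3-methylbut-2-en-1-yl]-2',6'-bis(3-methylbut-2-en-1-yl)-[1,1'-biphenyl]-3,3',4',5-tetrol (racemic, formed in situ) | CC(C)=CCc1cc(O)c(O)c(CC=C(C)C)c1-c1cc(O)c(C(C=C(C)C)N(Cc2ccccc2)Cc2ccccc2)c(O)c1 | intermediate
18 | 3-[3,4-dihydroxy-2,6-bis(3-methylbut-2-en-1-yl)phenyl]-5-hydroxy-6-(3-methylbut-2-en-1-ylidene)cyclohexa-2,4-dien-1-one (either geometry of the exocyclic alkene, formed in situ) | CC(C)=CCc1cc(O)c(O)c(CC=C(C)C)c1C1=CC(=O)C(=CC=C(C)C)C(O)=C1 | intermediate
19 | clusiachromene D, 4-(5-hydroxy-2,2-dimethyl-2H-chromen-7-yl)-3,5-bis(3-methylbut-2-en-1-yl)benzene-1,2-diol | CC(C)=CCc1cc(O)c(O)c(CC=C(C)C)c1-c1cc(O)c2c(c1)OC(C)(C)C=C2 | target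

Total step count: 8. Longest linear sequence: 6 steps (1, 2, 3, 6, 7, 8).

Steps most likely to fail

**Step 8.**
- Risk: iminium formation and alkenyl transfer may be sluggish on the strongly hydrogen-bonded, electron-rich aldehyde. The catechol may tie up the boronic acid, and it may oxidise under the warm amine conditions.
- Fallback: it sets out from 14 and comes back at 19. 2-Methylprop-1-enylmagnesium bromide is added to the protected aldehyde 14 (THF, −78 to 0 °C). This should give the racemic, doubly activated carbinol 1-[3,3',4',5-tetrakis(methoxymethoxy)-2',6'-bis(3-methylbut-2-en-1-yl)-[1,1'-biphenyl]-4-yl]-3-methylbut-2-en-1-ol F1. Methanolic HCl then removes the four acetals and ionises the carbinol, so the same ortho-quinone methide 18 is reached by dehydration and closes to 19. No boron reagent or amine meets the free catechol, at the price of making the two bonds in separate operations.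

**Step 3.**
- Risk: the ortho-bromoaryllithium may lose LiBr (aryne formation) before it is alkylated. The base may attack the benzylic-allylic CH2 of the first prenyl group, or the allylation may drift toward SN2′ attack.
- Fallback: it sets out from 5 and comes back at 7. Anion 6 is quenched at −78 °C with iodine, a trap faster than LiBr loss, to give 2-bromo-3-iodo-4,5-bis(methoxymethoxy)-1-(3-methylbut-2-en-1-yl)benzene F2. A linear-selective palladium-catalysed Negishi coupling with prenylzinc bromide (biarylphosphine ligand, THF, rt) then addresses the C–I bond in preference to C–Br and delivers 7. The C–C bond is thus made by cross-coupling instead of anion alkylation.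

**Step 7.**
- Risk: during the slow cleavage of four acetals, the acid may cyclise the prenyl group next to the newly freed ring-A phenol to a chroman, or it may hydrate the prenyl alkenes.
- Fallback: it sets out from 14 and comes back at 15, and it replaces Brønsted-acid solvolysis by a protecting-group exchange. TMSOTf with 2,2'-bipyridyl (CH2Cl2, 0 °C to rt) converts the aryl MOM ethers into aryl silyl ethers without free acid. This gives 2',6'-bis(3-methylbut-2-en-1-yl)-3,3',4',5-tetrakis(trimethylsilyloxy)-[1,1'-biphenyl]-4-carbaldehyde F3. Neutral hydrolysis (H2O–THF) then frees the four phenols of 15.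

Further compounds
F1 | step 8 | 1-[3,3',4',5-tetrakis(methoxymethoxy)-2',6'-bis(3-methylbut-2-en-1-yl)-[1,1'-biphenyl]-4-yl]-3-methylbut-2-en-1-ol (racemic) | COCOc1c(CC=C(C)C)c(-c2cc(OCOC)c(C(O)C=C(C)C)c(OCOC)c2)c(CC=C(C)C)cc1OCOC
F2 | step 3 | 2-bromo-3-iodo-4,5-bis(methoxymethoxy)-1-(3-methylbut-2-en-1-yl)benzene | COCOc1c(I)c(Br)c(CC=C(C)C)cc1OCOC
F3 | step 7 | 2',6'-bis(3-methylbut-2-en-1-yl)-3,3',4',5-tetrakis(trimethylsilyloxy)-[1,1'-biphenyl]-4-carbaldehyde | CC(C)=CCc1cc(O[Si](C)(C)C)c(O[Si](C)(C)C)c(CC=C(C)C)c1-c1cc(O[Si](C)(C)C)c(C=O)c(O[Si](C)(C)C)c1
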